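At 25 h, the reading time, the target in a flask fed for that long is what its catalyst turned over, less what over-reacted, so I asked first whether the catalyst keeps up.

| flask | substrate | free catalyst | temperature | remark | time |
|---|---|---|---|---|---|
| west | 1.2 M (fed, over 25 h) | 65 mM | 72 °C | run made earlier; the fed solution adds 0.50 times the starting volume |  |
| north-east | 2.4 M (fed, over 25 h) | 65 mM | 100 °C | run made earlier; the fed solution adds 0.50 times the starting volume |  |
| noon | 0.80 M (fed, over 25 h) | 65 mM | 60 °C | the fed solution adds 0.50 times the starting volume | 25 h |
| summer | 2.0 M (fed, over 25 h) | 65 mM | 90 °C | the fed solution adds 0.50 times the starting volume | 25 h |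
| dawn | 2.0 M (fed, over 25 h) | 65 mM | 110 °C | the fed solution adds 0.50 times the starting volume | 25 h |
| dusk | 1.3 M (fed, over 25 h) | 65 mM | 90 °C | the fed solution adds 0.50 times the starting volume | 25 h |
| autumn | 1.3 M (fed, over 15 h) | 65 mM | 105 °C | the fed solution adds 0.50 times the starting volume | 25 h |

| run | time / h | target / % | substrate / % |
|---|---|---|---|
| west | 3.00 | 0.6 | 9.1 |
| west | 8.00 | 3.9 | 23.7 |
| west | 15.0 | 9.8 | 44.8 |
| west | 25.0 | 19.8 | 74.6 |
| west | 30.0 | 24.0 | 69.9 |
| west | 50.0 | 43.4 | 50.0 |
| north-east | 2.00 | 4.5 | 2.4 |
| north-east | 4.00 | 11.7 | 2.6 |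
| north-east | 5.00 | 15.5 | 3.2 |
| north-east | 8.00 | 26.4 | 2.6 |
| north-east | 10.0 | 33.3 | 3.1 |
| north-east | 12.0 | 39.9 | 3.3 |

(scatter of a reading: 0.3 percentage points)

- the flasks by amount of target, in percent of the substrate charged, highest first, at 25 h (noon / summer / dawn / dusk / autumn)
- the same order at 5.0 h (noon / summer / dawn / dusk / autumn)
- the amount of target, in percent of the substrate charged of the flask you put first, at 25 h
- the amount of target, in percent of the substrate charged of the flask you put last, at 25 h

- amounts are per litre of the starting volume; all of the dose is in the solution fed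
- the numbers in the tables scatter with a standard deviation of 0.3 percentage points
- steps that have been proposed: substrate + free catalyst -> catalyst intermediate A; catalyst intermediate A -> catalyst intermediate B; catalyst intermediate B -> free catalyst + target; target -> over-reaction product
- percentages count the whole charge, also what has not yet gone in

Was the catalyst full in west? At 25.0 h target and substrate fell short of the charge by 67.2 mM, which matches the catalyst charge. I read the bound forms as the resting state of west, and the late slope of target gave a turnover number k_cat of 0.179 h⁻¹ at 72 °C. In north-east substrate stayed between 2.4 % and 3.3 %, so I took turnover to match the dose of 0.0960 M h⁻¹. Later shortfalls there grow and hold over-reaction product as well, so I took bound catalyst from the earliest one, 26.4 mM at 2.00 h, less than the charge. That gave k_cat as 3.64 h⁻¹ at 100 °C, a reading that carries the scatter of its one shortfall. Between the two temperatures k_cat rose by a factor of 20.3, which I spread evenly in ln k_cat over the degrees.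

Which flasks are overfed? For noon k_cat came to 0.0493 h⁻¹, so the feed load L was 9.99, L being the dosing rate over catalyst charge times k_cat. Noon, fed faster than it turns over, can deliver about 1/L, or 10.0 % of its charge. At 90 °C, L was 0.645 in dusk and 0.992 in summer.

What do hot flasks lose? The growing north-east shortfall gave over-reaction at 0.0181 h⁻¹. With the same rise per degree, and target made steadily, dusk keeps 92.7 % of the target it makes and dawn 55.5 %. I put dusk first and noon last.

The forecast gave dusk > summer > autumn > dawn > noon, then autumn > dawn > dusk > summer > noon at 5.0 h, with 76 % and 6.3 %, calling dusk “feed below capacity”; its noon stands below my 10.0 %.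

The flasks gave dusk > summer > autumn > dawn > noon, then autumn > dawn > dusk > summer > noon at 5.0 h, with 81.3 % and 5.44 %.

    substrate + free catalyst → catalyst intermediate A (k = 19.0 L mol⁻¹ h⁻¹, Ea = 74.0 kJ mol⁻¹)
    catalyst intermediate A → catalyst intermediate B (k = 2.10 h⁻¹, Ea = 121 kJ mol⁻¹)
    catalyst intermediate B → free catalyst + target (k = 4.40 h⁻¹, Ea = 102 kJ mol⁻¹)
    target → over-reaction product (k = 0.00600 h⁻¹, Ea = 116 kJ mol⁻¹)
    (constants at 90 °C)

Noon delivered 5.44 %, about half of 1/L, with 4.49 % of its catalyst free and 86.8 % of its substrate left. The same flask at 85 °C has L of 0.679, below 1, so the catalyst should keep up. It did: 44.4 % of the catalyst stayed free, substrate stood at 14.5 %, and target reached 77.9 %.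

The data are calculated on assumed constants; scatter was added.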